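# Total synthesis of the target

## Retrosynthetic overview

1. The target ⇐ spiro ketone 16 (equatorial MeMgBr addition sets the axial tertiary OH) ⇐ spiro nitro compound 15 (Nef reaction).
2. 15 ⇐ 13 + formaldehyde: a new "methylene stitch" joins the nitromethyl carbon and the triketone carbon, closing the spiro cyclohexane (last ring) and setting the spiro centre.
3. 13 ⇐ trione 5 + aldehyde 11 (reductive Knoevenagel alkylation); 5 ⇐ phloroglucinol by acylation and dearomative gem-diprenylation (the trione ring comes from the arene).
4. 11 ⇐ (E)-6-oxohept-2-enal 8 + nitromethane by an aminocatalytic asymmetric Michael/aldol domino (cyclopentane, first stereocentres); 8 ⇐ hex-5-en-2-one + crotonaldehyde (cross metathesis).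
5. Ring order: trione ring (dearomatised arene) → cyclopentane → spiro cyclohexane.

Assumption: β-triketones are drawn in one enol form (the tautomers interconvert); the bicyclic part is numbered as octahydroindene (C-1 = five-ring carbinol carbon, C-3a and C-7a = ring fusion with C-7a next to C-1, C-4 = six-ring carbon next to C-3a, C-6 = spiro carbon).

## Route

Step 1
Reactants: 1 phloroglucinol; 2 isobutyryl chloride
Product: 3 2-methyl-1-(2,4,6-trihydroxyphenyl)propan-1-one
Conditions: AlCl3 (3 equiv), PhNO2, 80 °C; then 1 M HCl
Reagents that add atoms: none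
Why: Friedel–Crafts C-acylation of the very electron-rich arene; the acyl group deactivates the ring so monoacylation is clean, and no stereocentre is formed.

Step 2
Reactants: 3 2-methyl-1-(2,4,6-trihydroxyphenyl)propan-1-one; 4 prenyl bromide (2.1 equiv)
Product: 5 3,5-dihydroxy-6,6-bis(3-methylbut-2-enyl)-2-(2-methylpropanoyl)cyclohexa-2,4-dien-1-one
Conditions: NaOMe (3 equiv), MeOH, 0 °C to rt
Reagents that add atoms: none
Why: Dearomative double C-allylation of the phenoxide acting as a vinylogous enolate, the second prenyl group entering at the already prenylated carbon as in lupulone-type syntheses (moderate yield expected; the 3,5-diprenyl isomer is removed by chromatography); no stereocentre is formed.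

Step 3
Reactants: 6 hex-5-en-2-one; 7 (E)-but-2-enal (4 equiv)
Product: 8 (E)-6-oxohept-2-enal
Conditions: second-generation Grubbs catalyst RuCl2(=CHPh)(PCy3)(1,3-dimesitylimidazolidin-2-ylidene) (2 mol %), CH2Cl2, 40 °C
Reagents that add atoms: none
Why: Olefin cross metathesis of a terminal alkene with an excess of the enal partner gives the E-enal under thermodynamic control; no stereocentre is formed.

Step 4
Reactants: 8 (E)-6-oxohept-2-enal; 9 nitromethane
Product: 11 (1S,2R,5R)-2-hydroxy-2-methyl-5-(nitromethyl)cyclopentane-1-carbaldehyde, via Michael adduct 10 (not isolated)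
Conditions: (S)-α,α-diphenylprolinol trimethylsilyl ether (10 mol %), PhCO2H (20 mol %), MeOH, 0 °C to rt
Reagents that add atoms: none
Why: Atom-economical 1:1 domino of iminium-ion Michael addition of nitromethane (the CPh2OSiMe3 group of the (S)-catalyst shields one face of the E-iminium ion, giving the R centre of 10 as the first stereocentre) and enamine 5-enolexo aldol addition of the catalyst-bound aldehyde to the methyl ketone; reversible aldol addition and α-epimerisation settle the two new centres with CHO trans to CH2NO2 and to CH3 and cis (hydrogen-bonded) to OH.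

Step 5
Reactants: 5 3,5-dihydroxy-6,6-bis(3-methylbut-2-enyl)-2-(2-methylpropanoyl)cyclohexa-2,4-dien-1-one; 11 (1S,2R,5R)-2-hydroxy-2-methyl-5-(nitromethyl)cyclopentane-1-carbaldehyde
Product: 13 3,5-dihydroxy-4-{[(1S,2R,5R)-2-hydroxy-2-methyl-5-(nitromethyl)cyclopentyl]methyl}-6,6-bis(3-methylbut-2-enyl)-2-(2-methylpropanoyl)cyclohexa-2,4-dien-1-one, via alkylidene trione 12 (not isolated)
Conditions: Hantzsch ester (diethyl 2,6-dimethyl-1,4-dihydropyridine-3,5-dicarboxylate, 1.1 equiv), ethylenediammonium diacetate (5 mol %), CH2Cl2, rt
Reagents that add atoms: none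
Why: Three-component reductive alkylation (Knoevenagel condensation at the only free ring CH of 5, then conjugate hydride transfer from the Hantzsch ester to 12, which outruns other reactions of the alkylidene trione); the carbinol and nitromethyl centres are untouched and the α-centre returns to the trans arrangement if it enolises through 12.

Step 6
Reactants: 13 3,5-dihydroxy-4-{[(1S,2R,5R)-2-hydroxy-2-methyl-5-(nitromethyl)cyclopentyl]methyl}-6,6-bis(3-methylbut-2-enyl)-2-(2-methylpropanoyl)cyclohexa-2,4-dien-1-one
Product: 15 spiro nitro compound (target skeleton with CH(NO2) at C-4 in place of C(CH3)(OH)), via nitroalkene 14 (not isolated)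
Conditions: (CH2O)n (1.2 equiv), pyrrolidine (1.3 equiv), toluene (0.01 M), 0 °C to rt; then aq. citric acid
Reagents that add atoms: formaldehyde (from paraformaldehyde), C=O
Why: Proposed new method: a formaldehyde-stitched [5+1] spiroannulation in which pyrrolidine converts the primary nitro group into nitroalkene 14 (nitro-Mannich reaction, then loss of the amine) and the fully enolised triketone carbon C-4 closes the cyclohexane by 6-endo Michael addition (its own aminomethylation is reversible); the only free oxyanion of the triketonate is the one next to C(prenyl)2, because the other flank oxygen is locked in the O–H···O=C bond to the isobutyryl group, and the pyrrolidinium NH2 can bridge that oxyanion to the developing nitronate only when this C–O is axial in the chair, which sets the spiro centre as in the target; the closest known reactions are the Mannich-base alkylation of C–H acids by nitroalkanes plus formaldehyde and the amine- or thiourea-catalysed Michael addition of 2-substituted cyclic 1,3-diones to nitroalkenes.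

Step 7
Reactants: 15 spiro nitro compound
Product: 16 spiro ketone (target skeleton with C=O at C-4)
Conditions: aq. TiCl3 (5 equiv), NH4OAc buffer (pH 5 to 6), THF/MeOH, 0 °C to rt
Reagents that add atoms: water, O
Why: Reductive Nef reaction of the McMurry type, in which trivalent titanium reduces the secondary nitro group to the imine and water hydrolyses it to the ketone under buffered conditions that spare the prenyl alkenes and the enolised triketone; the C–NO2 centre is erased and no other centre is touched.

Step 8
Reactants: 16 spiro ketone
Product: 17 target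
Conditions: MeMgBr (6 equiv), THF, −78 to −40 °C; then sat. aq. NH4Cl
Reagents that add atoms: methylmagnesium bromide, C[Mg]Br
Why: Grignard 1,2-addition to the only unhindered ketone (the enolised triketone and the tertiary alcohol are held as magnesium salts, and the other ring ketone lies between two quaternary carbons); the axial face is blocked by the axial C=O on the spiro carbon (1,3-diaxial, as in 3,3,5-trimethylcyclohexanone), so CH3 enters equatorially and the new OH is axial, as in the target.

## Compound list

1 | phloroglucinol (benzene-1,3,5-triol) | Oc1cc(O)cc(O)c1 | starting material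
2 | isobutyryl chloride (2-methylpropanoyl chloride) | CC(C)C(Cl)=O | starting material
3 | 2-methyl-1-(2,4,6-trihydroxyphenyl)propan-1-one | CC(C)C(=O)c1c(O)cc(O)cc1O | intermediate
4 | prenyl bromide (1-bromo-3-methylbut-2-ene) | CC(C)=CCBr | starting material
5 | 3,5-dihydroxy-6,6-bis(3-methylbut-2-enyl)-2-(2-methylpropanoyl)cyclohexa-2,4-dien-1-one | CC(C)=CCC1(CC=C(C)C)C(=O)C(C(=O)C(C)C)=C(O)C=C1O | intermediate
6 | hex-5-en-2-one | CC(=O)CCC=C | starting material
7 | (E)-but-2-enal (crotonaldehyde) | C/C=C/C=O | starting material
8 | (E)-6-oxohept-2-enal | CC(=O)CC/C=C/C=O | intermediate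
9 | nitromethane | C[N+](=O)[O-] | starting material
10 | (R)-3-(nitromethyl)-6-oxoheptanal (Michael adduct, not isolated) | O=CC[C@@H](CCC(C)=O)C[N+](=O)[O-] | intermediate
11 | (1S,2R,5R)-2-hydroxy-2-methyl-5-(nitromethyl)cyclopentane-1-carbaldehyde (CHO cis to OH, trans to CH3 and to CH2NO2) | O=C[C@H]1[C@@H](CC[C@@]1(C)O)C[N+](=O)[O-] | intermediate
12 | alkylidene trione: Knoevenagel adduct of 5 and 11, exocyclic C=CH on the ring carbon that was the free CH of 5, alkene geometry undefined, cyclopentane as in 11 (not isolated) | CC(C)=CCC1(CC=C(C)C)C(=O)C(=C[C@H]2[C@@H](CC[C@@]2(C)O)C[N+](=O)[O-])C(=O)C(C(=O)C(C)C)=C1O | intermediate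
13 | 3,5-dihydroxy-4-{[(1S,2R,5R)-2-hydroxy-2-methyl-5-(nitromethyl)cyclopentyl]methyl}-6,6-bis(3-methylbut-2-enyl)-2-(2-methylpropanoyl)cyclohexa-2,4-dien-1-one | CC(C)=CCC1(CC=C(C)C)C(=O)C(C(=O)C(C)C)=C(O)C(C[C@H]2[C@@H](CC[C@@]2(C)O)C[N+](=O)[O-])=C1O | intermediate
14 | nitroalkene: 13 with a 1-nitroethenyl group in place of the nitromethyl group (not isolated) | CC(C)=CCC1(CC=C(C)C)C(=O)C(C(=O)C(C)C)=C(O)C(C[C@H]2[C@@H](CC[C@@]2(C)O)C(=C)[N+](=O)[O-])=C1O | intermediate
15 | spiro nitro compound: trans-fused (1R,3aR,4R,7aS)-1-hydroxy-1-methyl-4-nitro-octahydroindene whose C-6 is C-6 of the 3-hydroxy-2-(2-methylpropanoyl)-4,4-bis(3-methylbut-2-enyl)cyclohex-2-ene-1,5-dione ring; the ring C=O next to C(prenyl)2 is axial; nitro equatorial (epimerisable) | CC(C)=CCC1(CC=C(C)C)C(=O)[C@]2(C[C@H]3[C@@H](CC[C@@]3(C)O)[C@H]([N+](=O)[O-])C2)C(=O)C(C(=O)C(C)C)=C1O | intermediate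
16 | spiro ketone: as 15 but with C=O at C-4, (1R,3aR,7aS), same spiro configuration | CC(C)=CCC1(CC=C(C)C)C(=O)[C@]2(C[C@H]3[C@@H](CC[C@@]3(C)O)C(=O)C2)C(=O)C(C(=O)C(C)C)=C1O | intermediate
17 | (1R,3aR,4S,7aS)-1,4-dihydroxy-1,4-dimethyl-octahydroindene, trans-fused, spiro at C-6 to the 3-hydroxy-2-(2-methylpropanoyl)-4,4-bis(3-methylbut-2-enyl)cyclohex-2-ene-1,5-dione ring; the ring C=O next to C(prenyl)2 is axial and cis to the axial 4-OH | CC(C)=CCC1(CC=C(C)C)C(=O)[C@]2(C[C@H]3[C@@H](CC[C@@]3(C)O)[C@@](C)(O)C2)C(=O)C(C(=O)C(C)C)=C1O | target

## Step count and risks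

Total step count: 8. Longest linear sequence: 6 steps (steps 3, 4, 5, 6, 7, 8, or equally steps 1, 2, 5, 6, 7, 8).

The three steps most likely to fail:

Step 4. The β-hydroxy aldehyde can lose water under aminocatalysis to give the cyclopentene carbaldehyde, and the nitronate can compete for the ketone (Henry reaction). The fallback reverses the order of bond formation. Setting out from 8, an enantioselective intramolecular Morita–Baylis–Hillman cyclisation (amino-acid-derived phosphine–thiourea catalyst) gives (R)-5-hydroxy-5-methylcyclopent-1-ene-1-carbaldehyde F1, which cannot dehydrate further. Nitromethane is then added under the iminium catalysis of step 4 (a known Michael addition to 1-cyclopentenecarbaldehydes), the catalyst directing the nitromethyl group to the face opposite the OH and the α-centre being protonated trans to both neighbours. The route is rejoined at 11.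

Step 6 (the proposed new step). The methylene stitch may give poor selectivity at the spiro centre if the ammonium bridge does not operate, and the primary nitro group may be hydroxymethylated twice. The fallback uses known reactions only. Setting out from 13, a Henry reaction with aqueous formaldehyde and catalytic Et3N gives nitro alcohol F2. Dehydration (DCC, CuCl, Et2O) gives nitroalkene 14, which Et3N cyclises by the ordinary Michael addition of a cyclic 1,3-dicarbonyl to a nitroalkene. The two spiro epimers formed without the template are separated by chromatography, and the route is rejoined at 15.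

Step 7. Any nitronate formed from 15 can undergo retro-Michael opening of the new ring, which would scramble the spiro centre, and the reduction may stop early. The fallback avoids nitronate chemistry and goes through the oxime. Setting out from 15, the nitro group is reduced only to the oxime (SnCl2, PhSH, Et3N) to give ketoxime F3, which is hydrolysed (aq. NaHSO3, then dilute HCl) to the ketone. The route is rejoined at 16.

Further compounds
F1 | step 4 | (R)-5-hydroxy-5-methylcyclopent-1-ene-1-carbaldehyde | O=CC1=CCC[C@@]1(C)O
F2 | step 6 | nitro alcohol (13 with CH(NO2)CH2OH in place of CH2NO2, new centre undefined) | CC(C)=CCC1(CC=C(C)C)C(=O)C(C(=O)C(C)C)=C(O)C(C[C@H]2[C@@H](CC[C@@]2(C)O)C(CO)[N+](=O)[O-])=C1O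
F3 | step 7 | ketoxime (oxime of spiro ketone 16, oxime geometry undefined) | CC(C)=CCC1(CC=C(C)C)C(=O)[C@]2(C[C@H]3[C@@H](CC[C@@]3(C)O)C(=NO)C2)C(=O)C(C(=O)C(C)C)=C1O
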